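Winter is the flask in question, E with X under a trace of Z, followed up to 40 h; midnight is the earlier run with more X.

| setting | winter | midnight | flask |
|---|---|---|---|
| E | 0.10 M | 0.10 M | 0.10 M |
| X | 1.5 equiv | 2.2 equiv | 1.50 equiv |
| Z | 0.01 mol% | 0.01 mol% | 0.01 mol% |
| remark | the very flask that is asked about, followed so far | run made earlier |  |
| time |  |  | 40 h |

- winter (time / h: L / %): 3.00: 10; 8.00: 11; 15.0: 14; 40.0: 21
- midnight (time / h: L / %): 2.00: 7; 6.00: 10; 10.0: 15; 15.0: 16

(standard deviation of a reading: 1.5 percentage points)

- a species is counted by the E in it: one Q counts as two
- L taken out counts as made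
- candidate steps: E + Z <-> G; L + Z <-> D + Z; J -> Z + L; X + G <-> J; 2 J -> Q
- additions bring no volume worth counting

- theta: at 40 h take out 90% of the L then present, then wait 3.0 d
- epsilon: at 40 h add Z, 100% of the amount charged, then wait 3.0 d
- eta: change nothing and wait 3.0 d more
- delta: at 40 h add X, 100% of the amount charged, then wait 3.0 d

- L, in percent of the E first charged, at 40 h
- the remedy with the largest gain of L, or "none" below 2 percentage points (theta / epsilon / eta / delta / none)
- L present, with what was taken out counted in, in percent of the E first charged, after theta
- L present, with what was taken out counted in, in percent of the E first charged, after delta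

Begin with the balance of E, the limiting reagent against 1.50 equiv of X. Winter read 21% of L at 40.0 h, so about 79.0% of its E remains unconverted. Yet its first 3.00 h gave 10% and its last 25.0 h gave 7 percentage points, a fall in speed that the balance of E cannot account for. X does little either: midnight at 15.0 h and winter at 15.0 h differ by 2 points, against a scatter of 1.5 points on each reading. So take the catalyst to be dying, by two J joining to Q. Such a second-order loss makes L rise by equal steps for equal factors of time.

Midnight gives a step of 4.5 points per factor e. Carried from its last reading to 40 h, that gives 20.4%, close to winter's own reading, which took no part in it. The weak link is a slope from two readings, uncertain by about 1.1 points. Winter's longer span gives 4.2 points, and the mean of the two, 4.4 points, is the log slope, the points of L gained per factor e of time.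

Waiting 3.0 d then gains 4.5 points. I give theta and delta the same gain as waiting, reaching 24.9%; for delta the ground is the closeness of the two runs at different X, and for theta it is an assumption. Fresh Z runs its own curve for 3.0 d, so it should gain 24 points, more than waiting, and my choice is epsilon.

The forecast gives 21.3% now, 27% after theta, 27.5% after delta, both above my figure, and epsilon as best, since “Fresh Z restarts the curve”.

The flask gives 20.4%. Epsilon gains 22 points, eta 4.6 points, and theta and delta 4.8 points each, reaching 25.2% and 25.2%.

    E + Z ⇌ G (K = 7.46 M⁻¹, k = 1.01 × 10⁵ M⁻¹ h⁻¹)
    L + Z ⇌ D + Z, rate k2*[Z]*[L] forward; the back reaction follows from the equilibrium constant (K = 14.9, k = 9680 M⁻¹ h⁻¹)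
    J → Z + L (k = 1470 h⁻¹)
    X + G ⇌ J (K = 103 M⁻¹, k = 2.62 × 10⁵ M⁻¹ h⁻¹)
    2 J → Q (k = 2.24 × 10⁵ M⁻¹ h⁻¹)

The neighbour flask differs from winter in its Z, 0.04 mol%. Under second-order loss, raising the charge by a factor acts like raising the time by that factor, so the log slope adds 6 points to 20.4%, making 26.4%. That neighbour flask stands at 26.6% of L, with 72% of its E left unbound.

The readings stem from a simulated flask for an exercise, and the scatter is random.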